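To whoever takes the bench next: the flask holds starting material at 1.4 M, and 35 mM of free catalyst goes in as 4 equal portions, the first at the start. We stop at 2.5 min. The question is how far apart the portions should stand.

| setting | summer | winter | autumn | maple | larch | alder | cedar | elm |
|---|---|---|---|---|---|---|---|---|
| starting material | 0.70 M | 1 M | 1.4 M | 1.4 M | 1.4 M | 1.4 M | 1.4 M | 1.4 M |
| free catalyst | 35 mM (in portions, 4) | 35 mM (in portions, 4) | 18 mM (in portions, 4) | 35 mM (in portions, 4) | 35 mM (in portions, 4) | 35 mM (in portions, 4) | 35 mM (in portions, 4) | 35 mM (in portions, 4) |
| remark | run made earlier; portions every 6.0 s | run made earlier; portions every 6.0 s | run made earlier; portions every 6.0 s | the portions of free catalyst follow each other after 6.0 s, the first at the start | the portions of free catalyst follow each other after 10 s, the first at the start | the portions of free catalyst follow each other after 15 s, the first at the start | the portions of free catalyst follow each other after 25 s, the first at the start | the portions of free catalyst follow each other after 30 s, the first at the start |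
| time |  |  |  | 2.5 min | 2.5 min | 2.5 min | 2.5 min | 2.5 min |

- summer (time / s: target / %, starting material / %): 10.0: 4.2, 94.7; 15.0: 8.2, 89.7; 40.0: 35.9, 62.3; 90.0: 67.0, 32.3
- winter (time / s: target / %, starting material / %): 10.0: 3.4, 96.1; 15.0: 6.9, 91.6; 40.0: 30.9, 67.2; 90.0: 63.3, 36.3
- autumn (time / s: target / %, starting material / %): 12.0: 2.4, 97.6; 30.0: 9.8, 90.1; 60.0: 21.9, 77.1; 90.0: 34.1, 65.1

(readings scatter by 0.3 percentage points)

- amount of target at the end, in percent of the starting material charged for maple, larch, alder, cedar, elm, in this order
- how the row runs (rises all the way / hardly changes / rises, then falls / falls, then rises / falls all the way)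

- the numbers in the tables scatter with a standard deviation of 0.3 percentage points
- steps that have been proposed: 2 free catalyst -> spent catalyst; catalyst intermediate B -> free catalyst + target; catalyst intermediate A -> catalyst intermediate B; starting material + free catalyst <-> catalyst intermediate A
- "hardly changes" means that all values lie within two and a half points (for a concentration: within two and a half percent of the largest)

We reckon with x, the fraction of starting material left. Target is close to one minus x: in winter at 90.0 s the two readings miss the whole by 0.4 percentage points.

The catalyst arrives in portions, so we take off its mean wait d, the interval times one less than the number of portions, over two. For maple, d is 9.00 s. Winter then reads the logarithm of one over x, divided by t minus d, as 0.769 min⁻¹ at 40.0 s and 0.751 min⁻¹ at 90.0 s. These two winter values lie close, so we assume a fall first order in x for our reckoning.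

Autumn has our starting concentration with 18 mM of catalyst and reads 0.318 min⁻¹ at 90.0 s. Scaling by the charge, which is our own assumption, gives 0.618 min⁻¹. This is λ, the running constant: the logarithm of one over x per unit of time after the mean wait.

When you come at the end, we expect maple to hold x = 23.4%, so target near 76.6%. Elm, with d = 45.0 s, should hold x = 33.9%, so target near 66.1%. Elm has less working time than maple, so our row falls. Do not stretch the interval. We have counted no catalyst spared from the step of two free catalyst to spent catalyst.

The forecast differs. It gives 72%, 75%, 76.5%, 75.5% and 73.5%, a row that rises, then falls, and it warns that “capture speed decides whether the early rise is real”.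

The flask gives 77.7%, 76.6%, 74.9%, 71.1% and 68.7%; the row falls all the way.

    2 free catalyst → spent catalyst (k = 0.520 L mol⁻¹ s⁻¹)
    catalyst intermediate B → free catalyst + target (k = 1.10 s⁻¹)
    catalyst intermediate A → catalyst intermediate B (k = 1.00 s⁻¹)
    starting material + free catalyst ⇌ catalyst intermediate A (K = 7.10 L mol⁻¹, k = 1.10 L mol⁻¹ s⁻¹)

At the end, elm has 37.5% of its catalyst spent and maple 52.7%, so elm spent less and still made less target. The running constant reckoned 23.4% of starting material for maple, where 22% stands. For elm it reckoned 33.9%, where 31% stands.

(The readings come from a simulation with constants of no real substance, noise included.)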